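**Retrosynthetic overview**

- Feature: on ring A the carbon bearing the pyran oxygen (C8a–O1) and the carbon bearing the methylene bridge to ring D (C8) are adjacent, between the C4a side chain and the C7 oxygen. An aryne across C8–C8a therefore allows O1–C8a and C8–C(bridge) to be made in one operation.
- Last disconnections: the Ar–CH2–Ar bridge goes back to a diaryl carbinol (ionic deoxygenation), and all phenols and the C3 hydroxyl to benzyl ethers. The carbinol is cut at O1–C8a and C8–CH(OH) into an o-silylaryl triflate with a tethered C2 oxygen and the ring D aldehyde.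
- Aryne precursor: the C2 oxygen is carried as its trimethylsilyl ether, so that fluoride releases the alkoxide and the aryne together and no Brønsted acid is formed. The silyl triflate comes from an o-bromophenol by O-to-C silyl migration, and the anti C2–O/C3–OBn pair from chelation-controlled reduction of an α-benzyloxy ketone (Weinreb amide plus ring B Grignard reagent). C3 comes from methyl (S)-glycidate opened by a ring A arylcopper.
- Ring D aldehyde: Friedel–Crafts acylation of 2-methylphloroglucinol with (R)-2-methylbutanoyl chloride, selective dibenzylation, methylation of the chelated hydroxyl, formylation of the last free position.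
- Ring order: rings A, B and D are bought as benzene rings; ring C (the pyran) is the only ring formed, in the key step.

Key step: step 14

Remark: the carbinol carbon formed in step 14 is written without configuration; both epimers are expected and both should give 28 in step 15.

**Route**

Step 1
Reactants: 1 2-methylphloroglucinol; 2 (R)-2-methylbutanoic acid
Product: 4 (2R)-2-methyl-1-(2,4,6-trihydroxy-3-methylphenyl)butan-1-one, via (R)-2-methylbutanoyl chloride 3 (not isolated)
Conditions: 2, (COCl)2, DMF (cat.), CH2Cl2, 0 °C to rt; then 1, AlCl3, PhNO2/CH2Cl2, 0 °C to rt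
Reagents that add atoms: none
Why: Friedel–Crafts C-acylation of the symmetric, strongly activated triol at one of its two equivalent free positions should give a single ketone, and the α-stereocentre of 3 is carried over unchanged because acylium formation and ring attack at 0 °C are faster than loss of the α-proton.

Step 2
Reactants: 4 (2R)-2-methyl-1-(2,4,6-trihydroxy-3-methylphenyl)butan-1-one
Product: 5 (2R)-1-[4,6-bis(benzyloxy)-2-hydroxy-3-methylphenyl]-2-methylbutan-1-one
Conditions: BnBr (2.1 equiv), K2CO3, DMF, rt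
Reagents that add atoms: benzyl bromide, BrCc1ccccc1
Why: Williamson etherification should take the free para hydroxyl and then the chelated hydroxyl at C6, which has only hydrogen on its other side, and leave the C2 hydroxyl, which is hydrogen-bonded to the ketone and shielded by the C3 methyl group.

Step 3
Reactants: 5 (2R)-1-[4,6-bis(benzyloxy)-2-hydroxy-3-methylphenyl]-2-methylbutan-1-one
Product: 6 (2R)-1-[4,6-bis(benzyloxy)-2-methoxy-3-methylphenyl]-2-methylbutan-1-one
Conditions: MeI, K2CO3, DMF, 40 °C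
Reagents that add atoms: iodomethane, CI
Why: Williamson methylation of the last, chelated and hindered phenol needs only a small electrophile and gentle warming, and carbonate is too weak a base to enolise the twisted aryl ketone, so the α-stereocentre stays.

Step 4
Reactants: 6 (2R)-1-[4,6-bis(benzyloxy)-2-methoxy-3-methylphenyl]-2-methylbutan-1-one
Product: 8 2,6-bis(benzyloxy)-4-methoxy-3-methyl-5-[(2R)-2-methylbutanoyl]benzaldehyde, via chloro(methoxy)methyl arene 7 (not isolated)
Conditions: Cl2CHOMe, AgOTf, CH2Cl2, −78 °C; then aq. NaHCO3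
Reagents that add atoms: dichloromethyl methyl ether, COC(Cl)Cl; water, O
Why: Rieche formylation, an electrophilic aromatic substitution, can only occur at the single free ring position, which is ortho to both benzyloxy groups and para to the methoxy group; the silver-promoted variant runs at −78 °C, so benzyl ethers and the α-stereocentre are spared, and water at work-up turns 7 into the aldehyde.

Step 5
Reactants: 9 3,5-bis(benzyloxy)phenol
Product: 10 3,5-bis(benzyloxy)-2,6-dibromophenol
Conditions: NBS (2.05 equiv), iPr2NH (0.2 equiv), CH2Cl2, −78 to 0 °C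
Reagents that add atoms: N-bromosuccinimide, O=C1CCC(=O)N1Br
Why: Amine-mediated electrophilic bromination of a phenol is ortho-selective because the N-bromoamine is held by the phenolic hydrogen bond, and the para position is in addition flanked by two benzyloxy groups, so both ortho positions should be brominated.

Step 6
Reactants: 10 3,5-bis(benzyloxy)-2,6-dibromophenol
Product: 11 [3,5-bis(benzyloxy)-2,6-dibromophenoxy]tri(propan-2-yl)silane
Conditions: iPr3SiOTf, 2,6-lutidine, CH2Cl2, 0 °C to rt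
Reagents that add atoms: triisopropylsilyl trifluoromethanesulfonate, CC(C)[Si](OS(=O)(=O)C(F)(F)F)(C(C)C)C(C)C
Why: Silylation of the acidic, hindered phenol with the silyl triflate gives an ether that withstands Grignard, silver oxide and borohydride conditions and is later removed by fluoride without acid.

Step 7
Reactants: 11 [3,5-bis(benzyloxy)-2,6-dibromophenoxy]tri(propan-2-yl)silane; 12 methyl (2S)-oxirane-2-carboxylate (methyl (S)-glycidate)
Product: 14 methyl (2S)-3-[4,6-bis(benzyloxy)-3-bromo-2-{[tri(propan-2-yl)silyl]oxy}phenyl]-2-hydroxypropanoate, via arylmagnesium chloride 13 (not isolated)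
Conditions: iPrMgCl·LiCl (1.05 equiv), THF, −15 to 0 °C; then CuI (10 mol%), 12, −40 to −10 °C; then 1 M HCl
Reagents that add atoms: none
Why: Bromine–magnesium exchange at one of the two equivalent bromines (each activated by two ortho oxygens) followed by copper-catalysed SN2 opening of the glycidic ester at its unsubstituted C3 forms the C4a–C4 bond without touching the stereocentre of 12, which becomes C3 of the flavan with S configuration.

Step 8
Reactants: 14 methyl (2S)-3-[4,6-bis(benzyloxy)-3-bromo-2-{[tri(propan-2-yl)silyl]oxy}phenyl]-2-hydroxypropanoate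
Product: 15 methyl (2S)-2-(benzyloxy)-3-[4,6-bis(benzyloxy)-3-bromo-2-{[tri(propan-2-yl)silyl]oxy}phenyl]propanoate
Conditions: BnBr, Ag2O, 4 Å MS, toluene, rt, dark
Reagents that add atoms: benzyl bromide, BrCc1ccccc1
Why: Silver oxide-mediated Williamson benzylation is neutral, so the α-hydroxy ester is not racemised and the electron-rich ring A is not benzylated at carbon as it could be under acid.

Step 9
Reactants: 15 methyl (2S)-2-(benzyloxy)-3-[4,6-bis(benzyloxy)-3-bromo-2-{[tri(propan-2-yl)silyl]oxy}phenyl]propanoate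
Product: 16 (2S)-2-(benzyloxy)-3-[4,6-bis(benzyloxy)-3-bromo-2-{[tri(propan-2-yl)silyl]oxy}phenyl]-N-methoxy-N-methylpropanamide
Conditions: MeNH(OMe)·HCl, iPrMgCl, THF, −20 °C
Reagents that add atoms: N,O-dimethylhydroxylamine hydrochloride, CNOC.Cl
Why: Aminolysis of the methyl ester by the chloromagnesium amide of N,O-dimethylhydroxylamine (Weinreb amide formation) proceeds at −20 °C, where neither the ring bromide nor the α-stereocentre reacts.

Step 10
Reactants: 16 (2S)-2-(benzyloxy)-3-[4,6-bis(benzyloxy)-3-bromo-2-{[tri(propan-2-yl)silyl]oxy}phenyl]-N-methoxy-N-methylpropanamide; 17 1,2-bis(benzyloxy)-4-bromobenzene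
Product: 19 (2S)-2-(benzyloxy)-1-[3,4-bis(benzyloxy)phenyl]-3-[4,6-bis(benzyloxy)-3-bromo-2-{[tri(propan-2-yl)silyl]oxy}phenyl]propan-1-one, via arylmagnesium bromide 18 (not isolated)
Conditions: 17, Mg, THF, rt; then 16, THF, −10 to 0 °C; then cold 1 M HCl
Reagents that add atoms: none
Why: Weinreb ketone synthesis: the chelated tetrahedral adduct holds until the acidic quench, so there is no second addition and no enolisation of the α-benzyloxy ketone under basic conditions, and a Grignard reagent, unlike an aryllithium, does not exchange with the ring A bromide.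

Step 11
Reactants: 19 (2S)-2-(benzyloxy)-1-[3,4-bis(benzyloxy)phenyl]-3-[4,6-bis(benzyloxy)-3-bromo-2-{[tri(propan-2-yl)silyl]oxy}phenyl]propan-1-one
Product: 20 (1R,2S)-2-(benzyloxy)-1-[3,4-bis(benzyloxy)phenyl]-3-[4,6-bis(benzyloxy)-3-bromo-2-{[tri(propan-2-yl)silyl]oxy}phenyl]propan-1-ol
Conditions: Zn(BH4)2, Et2O/CH2Cl2, −78 to −30 °C; then aq. NH4Cl
Reagents that add atoms: none
Why: Chelation-controlled reduction (Cram chelate model): zinc bridges the carbonyl and benzyloxy oxygens and hydride enters from the face opposite the CH2Ar group, which sets the carbinol carbon (flavan C2) as R, anti to the C3 oxygen.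

Step 12
Reactants: 20 (1R,2S)-2-(benzyloxy)-1-[3,4-bis(benzyloxy)phenyl]-3-[4,6-bis(benzyloxy)-3-bromo-2-{[tri(propan-2-yl)silyl]oxy}phenyl]propan-1-ol
Product: 21 3,5-bis(benzyloxy)-2-{(2S,3R)-2-(benzyloxy)-3-[3,4-bis(benzyloxy)phenyl]-3-hydroxypropyl}-6-bromophenol
Conditions: Bu4NF (1.1 equiv), AcOH (1.1 equiv), THF, 0 °C
Reagents that add atoms: none
Why: Fluoride-induced cleavage of the aryl silyl ether, driven by the Si–F bond and the phenoxide leaving group, frees the phenol under buffered conditions that leave the benzylic alcohol, the bromide and the benzyl ethers alone.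

Step 13
Reactants: 21 3,5-bis(benzyloxy)-2-{(2S,3R)-2-(benzyloxy)-3-[3,4-bis(benzyloxy)phenyl]-3-hydroxypropyl}-6-bromophenol
Product: 24 3,5-bis(benzyloxy)-2-{(2S,3R)-2-(benzyloxy)-3-[3,4-bis(benzyloxy)phenyl]-3-[(trimethylsilyl)oxy]propyl}-6-(trimethylsilyl)phenyl trifluoromethanesulfonate, via bis(trimethylsilyl) ether 22 (not isolated), via lithium silylphenoxide 23 (not isolated)
Conditions: HMDS, Me3SiCl (5 mol%), THF, 60 °C, then evaporation; n-BuLi (1.1 equiv), THF, −78 °C; Tf2O, −78 to 0 °C; aq. NaHCO3; Et3N-deactivated silica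
Reagents that add atoms: hexamethyldisilazane, C[Si](C)(C)N[Si](C)(C)C; trifluoromethanesulfonic anhydride, O=S(=O)(OS(=O)(=O)C(F)(F)F)C(F)(F)F
Why: Exhaustive O-silylation, bromine–lithium exchange and anionic 1,3 O-to-C silyl migration (retro-Brook rearrangement) move the phenolic silicon to C8, and the hindered phenoxide 23 is then triflated at oxygen, the standard one-pot route to o-silylaryl triflates; the alkyl silyl ether is inert to both reagents at −78 °C.

Step 14
Reactants: 24 3,5-bis(benzyloxy)-2-{(2S,3R)-2-(benzyloxy)-3-[3,4-bis(benzyloxy)phenyl]-3-[(trimethylsilyl)oxy]propyl}-6-(trimethylsilyl)phenyl trifluoromethanesulfonate; 8 2,6-bis(benzyloxy)-4-methoxy-3-methyl-5-[(2R)-2-methylbutanoyl]benzaldehyde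
Product: 27 (2R)-1-[2,4-bis(benzyloxy)-3-{[(2R,3S)-3,5,7-tris(benzyloxy)-2-[3,4-bis(benzyloxy)phenyl]-3,4-dihydro-2H-chromen-8-yl](hydroxy)methyl}-6-methoxy-5-methylphenyl]-2-methylbutan-1-one, via aryne alkoxide 25 (not isolated), via C8 arylpotassium 26 (not isolated)
Conditions: KF (4 equiv), 18-crown-6 (4 equiv), 4 Å MS, 8 (2.5 equiv), THF, 0 °C to rt, 24 added over 4 h; then H2O
Reagents that add atoms: none
Why: Proposed new method: fluoride first cleaves the O–SiMe3 bond to give the potassium C2 alkoxide and then attacks the ring silicon, expelling triflate to give the C8–C8a aryne 25; the tethered alkoxide adds to C8a and the C8 carbanion 26 so formed adds to the aldehyde carbon of 8, so that O1–C8a and C8–C(bridge) arise in one flask. The closest known reaction types are tethered alkoxide additions to arynes that give chromans and fluoride-triggered three-component couplings in which the aryl anion left by nucleophilic addition to an aryne is captured by an aldehyde; their union on an oxygen nucleophile carrying stereocentres and on an aryl anion this hindered has not been shown. Ring C closes by 6-exo-dig attack of oxygen on the in-plane π bond of the aryne; attack at C8 is geometrically impossible for a three-atom tether, and C8a is also the electronically matched terminus because the C7 benzyloxy group stabilises negative charge at C8 inductively. C2 and C3 keep their configuration because the C2 oxygen itself is the nucleophile and no bond to either carbon is broken; the carbinol carbon is the only new stereocentre, it is not controlled, and it is erased in step 15. The selectivity needed is capture of 26 by the aldehyde in preference to protonation, C-silylation or attack on the ketone or on a triflate sulfur: the alkoxide is released from a silyl ether so that no Brønsted acid is formed, THF and crown-complexed KF offer no acidic C–H, 24 is added slowly to an excess of 8, and the ketone of 8 is shielded by two ortho substituents and an α-branch.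

Step 15
Reactants: 27 (2R)-1-[2,4-bis(benzyloxy)-3-{[(2R,3S)-3,5,7-tris(benzyloxy)-2-[3,4-bis(benzyloxy)phenyl]-3,4-dihydro-2H-chromen-8-yl](hydroxy)methyl}-6-methoxy-5-methylphenyl]-2-methylbutan-1-one
Product: 28 (2R)-1-[2,4-bis(benzyloxy)-3-{[(2R,3S)-3,5,7-tris(benzyloxy)-2-[3,4-bis(benzyloxy)phenyl]-3,4-dihydro-2H-chromen-8-yl]methyl}-6-methoxy-5-methylphenyl]-2-methylbutan-1-one
Conditions: Et3SiH, CF3CO2H, CH2Cl2, −20 to 0 °C
Reagents that add atoms: none
Why: Ionic hydrogenation: acid ionises the doubly benzylic carbinol to a diarylmethyl cation stabilised by two trioxygenated rings and triethylsilane delivers hydride, so both epimers of 27 give one product, while at low temperature the flavan C2–O1 bond, the benzyl ethers and the twisted ketone do not ionise.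

Step 16
Reactants: 28 (2R)-1-[2,4-bis(benzyloxy)-3-{[(2R,3S)-3,5,7-tris(benzyloxy)-2-[3,4-bis(benzyloxy)phenyl]-3,4-dihydro-2H-chromen-8-yl]methyl}-6-methoxy-5-methylphenyl]-2-methylbutan-1-one
Product: 29 (2R)-1-[3-{[(2R,3S)-2-(3,4-dihydroxyphenyl)-3,5,7-trihydroxy-3,4-dihydro-2H-chromen-8-yl]methyl}-2,4-dihydroxy-6-methoxy-5-methylphenyl]-2-methylbutan-1-one (CNP0299940.2)
Conditions: H2 (1 atm), Pd(OH)2/C, THF/MeOH, rt, argon work-up
Reagents that add atoms: none
Why: Catalytic hydrogenolysis cleaves the seven benzyl ethers, and under neutral conditions at room temperature the diarylmethane, the flavan C2–O1 bond and the hindered, hydrogen-bonded aryl ketone are not reduced.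

**Compound list**

1 | 2-methylphloroglucinol (2-methylbenzene-1,3,5-triol) | Cc1c(O)cc(O)cc1O | starting material
2 | (R)-2-methylbutanoic acid | CC[C@@H](C)C(=O)O | starting material
3 | (R)-2-methylbutanoyl chloride | CC[C@@H](C)C(=O)Cl | intermediate (not isolated)
4 | (2R)-2-methyl-1-(2,4,6-trihydroxy-3-methylphenyl)butan-1-one | CC[C@@H](C)C(=O)c1c(O)cc(O)c(C)c1O | intermediate
5 | (2R)-1-[4,6-bis(benzyloxy)-2-hydroxy-3-methylphenyl]-2-methylbutan-1-one | CC[C@@H](C)C(=O)c1c(OCc2ccccc2)cc(OCc2ccccc2)c(C)c1O | intermediate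
6 | (2R)-1-[4,6-bis(benzyloxy)-2-methoxy-3-methylphenyl]-2-methylbutan-1-one | CC[C@@H](C)C(=O)c1c(OCc2ccccc2)cc(OCc2ccccc2)c(C)c1OC | intermediate
7 | (2R)-1-{4,6-bis(benzyloxy)-5-[chloro(methoxy)methyl]-2-methoxy-3-methylphenyl}-2-methylbutan-1-one | CC[C@@H](C)C(=O)c1c(OCc2ccccc2)c(C(Cl)OC)c(OCc2ccccc2)c(C)c1OC | intermediate (not isolated)
8 | 2,6-bis(benzyloxy)-4-methoxy-3-methyl-5-[(2R)-2-methylbutanoyl]benzaldehyde | CC[C@@H](C)C(=O)c1c(OCc2ccccc2)c(C=O)c(OCc2ccccc2)c(C)c1OC | intermediate
9 | 3,5-bis(benzyloxy)phenol | Oc1cc(OCc2ccccc2)cc(OCc2ccccc2)c1 | starting material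
10 | 3,5-bis(benzyloxy)-2,6-dibromophenol | Oc1c(Br)c(OCc2ccccc2)cc(OCc2ccccc2)c1Br | intermediate
11 | [3,5-bis(benzyloxy)-2,6-dibromophenoxy]tri(propan-2-yl)silane | CC(C)[Si](Oc1c(Br)c(OCc2ccccc2)cc(OCc2ccccc2)c1Br)(C(C)C)C(C)C | intermediate
12 | methyl (2S)-oxirane-2-carboxylate | COC(=O)[C@@H]1CO1 | starting material
13 | [4,6-bis(benzyloxy)-3-bromo-2-{[tri(propan-2-yl)silyl]oxy}phenyl]magnesium chloride | CC(C)[Si](Oc1c(Br)c(OCc2ccccc2)cc(OCc2ccccc2)c1[Mg]Cl)(C(C)C)C(C)C | intermediate (not isolated)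
14 | methyl (2S)-3-[4,6-bis(benzyloxy)-3-bromo-2-{[tri(propan-2-yl)silyl]oxy}phenyl]-2-hydroxypropanoate | COC(=O)[C@@H](O)Cc1c(O[Si](C(C)C)(C(C)C)C(C)C)c(Br)c(OCc2ccccc2)cc1OCc1ccccc1 | intermediate
15 | methyl (2S)-2-(benzyloxy)-3-[4,6-bis(benzyloxy)-3-bromo-2-{[tri(propan-2-yl)silyl]oxy}phenyl]propanoate | COC(=O)[C@@H](OCc1ccccc1)Cc1c(O[Si](C(C)C)(C(C)C)C(C)C)c(Br)c(OCc2ccccc2)cc1OCc1ccccc1 | intermediate
16 | (2S)-2-(benzyloxy)-3-[4,6-bis(benzyloxy)-3-bromo-2-{[tri(propan-2-yl)silyl]oxy}phenyl]-N-methoxy-N-methylpropanamide | CON(C)C(=O)[C@@H](OCc1ccccc1)Cc1c(O[Si](C(C)C)(C(C)C)C(C)C)c(Br)c(OCc2ccccc2)cc1OCc1ccccc1 | intermediate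
17 | 1,2-bis(benzyloxy)-4-bromobenzene | Brc1ccc(OCc2ccccc2)c(OCc2ccccc2)c1 | starting material
18 | [3,4-bis(benzyloxy)phenyl]magnesium bromide | Br[Mg]c1ccc(OCc2ccccc2)c(OCc2ccccc2)c1 | intermediate (not isolated)
19 | (2S)-2-(benzyloxy)-1-[3,4-bis(benzyloxy)phenyl]-3-[4,6-bis(benzyloxy)-3-bromo-2-{[tri(propan-2-yl)silyl]oxy}phenyl]propan-1-one | O=C(c1ccc(OCc2ccccc2)c(OCc2ccccc2)c1)[C@@H](OCc1ccccc1)Cc1c(O[Si](C(C)C)(C(C)C)C(C)C)c(Br)c(OCc2ccccc2)cc1OCc1ccccc1 | intermediate
20 | (1R,2S)-2-(benzyloxy)-1-[3,4-bis(benzyloxy)phenyl]-3-[4,6-bis(benzyloxy)-3-bromo-2-{[tri(propan-2-yl)silyl]oxy}phenyl]propan-1-ol | CC(C)[Si](Oc1c(Br)c(OCc2ccccc2)cc(OCc2ccccc2)c1C[C@H](OCc1ccccc1)[C@H](O)c1ccc(OCc2ccccc2)c(OCc2ccccc2)c1)(C(C)C)C(C)C | intermediate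
21 | 3,5-bis(benzyloxy)-2-{(2S,3R)-2-(benzyloxy)-3-[3,4-bis(benzyloxy)phenyl]-3-hydroxypropyl}-6-bromophenol | Oc1c(Br)c(OCc2ccccc2)cc(OCc2ccccc2)c1C[C@H](OCc1ccccc1)[C@H](O)c1ccc(OCc2ccccc2)c(OCc2ccccc2)c1 | intermediate
22 | [3,5-bis(benzyloxy)-2-{(2S,3R)-2-(benzyloxy)-3-[3,4-bis(benzyloxy)phenyl]-3-[(trimethylsilyl)oxy]propyl}-6-bromophenoxy]trimethylsilane | C[Si](C)(C)Oc1c(Br)c(OCc2ccccc2)cc(OCc2ccccc2)c1C[C@H](OCc1ccccc1)[C@H](O[Si](C)(C)C)c1ccc(OCc2ccccc2)c(OCc2ccccc2)c1 | intermediate (not isolated)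
23 | lithium 3,5-bis(benzyloxy)-2-{(2S,3R)-2-(benzyloxy)-3-[3,4-bis(benzyloxy)phenyl]-3-[(trimethylsilyl)oxy]propyl}-6-(trimethylsilyl)phenoxide | [Li+].[O-]c1c([Si](C)(C)C)c(OCc2ccccc2)cc(OCc2ccccc2)c1C[C@H](OCc1ccccc1)[C@H](O[Si](C)(C)C)c1ccc(OCc2ccccc2)c(OCc2ccccc2)c1 | intermediate (not isolated)
24 | 3,5-bis(benzyloxy)-2-{(2S,3R)-2-(benzyloxy)-3-[3,4-bis(benzyloxy)phenyl]-3-[(trimethylsilyl)oxy]propyl}-6-(trimethylsilyl)phenyl trifluoromethanesulfonate | C[Si](C)(C)c1c(OCc2ccccc2)cc(OCc2ccccc2)c(C[C@H](OCc2ccccc2)[C@H](O[Si](C)(C)C)c2ccc(OCc3ccccc3)c(OCc3ccccc3)c2)c1OS(=O)(=O)C(F)(F)F | intermediate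
25 | potassium (1R,2S)-2-(benzyloxy)-1-[3,4-bis(benzyloxy)phenyl]-3-[4,6-bis(benzyloxy)-2,3-didehydrophenyl]propan-1-olate | [K+].[O-][C@H](c1ccc(OCc2ccccc2)c(OCc2ccccc2)c1)[C@@H](OCc1ccccc1)CC1=C(OCc2ccccc2)C=C(OCc2ccccc2)C#C1 | intermediate (not isolated)
26 | potassium (2R,3S)-3,5,7-tris(benzyloxy)-2-[3,4-bis(benzyloxy)phenyl]-3,4-dihydro-2H-chromen-8-ide | [K+].[c-]1c(OCc2ccccc2)cc(OCc2ccccc2)c2c1O[C@H](c1ccc(OCc3ccccc3)c(OCc3ccccc3)c1)[C@@H](OCc1ccccc1)C2 | intermediate (not isolated)
27 | (2R)-1-[2,4-bis(benzyloxy)-3-{[(2R,3S)-3,5,7-tris(benzyloxy)-2-[3,4-bis(benzyloxy)phenyl]-3,4-dihydro-2H-chromen-8-yl](hydroxy)methyl}-6-methoxy-5-methylphenyl]-2-methylbutan-1-one | CC[C@@H](C)C(=O)c1c(OCc2ccccc2)c(C(O)c2c(OCc4ccccc4)cc(OCc4ccccc4)c3c2O[C@H](c2ccc(OCc4ccccc4)c(OCc4ccccc4)c2)[C@@H](OCc2ccccc2)C3)c(OCc2ccccc2)c(C)c1OC | intermediate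
28 | (2R)-1-[2,4-bis(benzyloxy)-3-{[(2R,3S)-3,5,7-tris(benzyloxy)-2-[3,4-bis(benzyloxy)phenyl]-3,4-dihydro-2H-chromen-8-yl]methyl}-6-methoxy-5-methylphenyl]-2-methylbutan-1-one | CC[C@@H](C)C(=O)c1c(OCc2ccccc2)c(Cc2c(OCc4ccccc4)cc(OCc4ccccc4)c3c2O[C@H](c2ccc(OCc4ccccc4)c(OCc4ccccc4)c2)[C@@H](OCc2ccccc2)C3)c(OCc2ccccc2)c(C)c1OC | intermediate
29 | (2R)-1-[3-{[(2R,3S)-2-(3,4-dihydroxyphenyl)-3,5,7-trihydroxy-3,4-dihydro-2H-chromen-8-yl]methyl}-2,4-dihydroxy-6-methoxy-5-methylphenyl]-2-methylbutan-1-one | CC[C@@H](C)C(=O)c1c(O)c(Cc2c(O)cc(O)c3c2O[C@H](c2ccc(O)c(O)c2)[C@@H](O)C3)c(O)c(C)c1OC | target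

**Step count and risks**

Total steps: 16. Longest linear sequence: 12 steps (steps 5 to 16, from 9).

Steps most likely to fail:

1. Step 14 (proposed new method). The C8 carbanion may be quenched before it meets the aldehyde: by proton transfer from the neighbouring benzylic OCH2 of the C7 benzyloxy group, by silyl transfer from Me3SiF or from unreacted 24, or by attack on a triflate sulfur. The alkoxide may also remove the α-proton of the ketone in 8 and erode that stereocentre. Fallback with known chemistry, setting out from 24: CsF in MeCN containing tert-butanol frees the alcohol and the aryne, and the O–H bond adds across the aryne (proton-terminated hydroalkoxylation of an aryne), which should give (2R,3S)-3,5,7-tris(benzyloxy)-2-[3,4-bis(benzyloxy)phenyl]-3,4-dihydro-2H-chromene F1. NBS in CH2Cl2 at −20 °C should then brominate C8, the usual site in benzylated catechins, to give the 8-bromo compound F2. Bromine–lithium exchange with n-BuLi in THF at −78 °C and addition of the aryllithium to 8 returns to the route at 27.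

2. Step 13. The aryllithium formed by bromine–lithium exchange may abstract a benzylic proton of the C7 benzyloxy group faster than silicon migrates. Incomplete silylation of the secondary alcohol would lead to its triflation and loss of the side chain. The electron-rich aryl–silicon bond may also be cleaved by acid traces during isolation. Fallback, setting out from 21: camphorsulfonic acid (cat.) in CH2Cl2 at 0 °C ionises the benzylic alcohol and the phenol captures the cation. This should give mainly the 2,3-trans chroman, (2R,3S)-8-bromo-3,5,7-tris(benzyloxy)-2-[3,4-bis(benzyloxy)phenyl]-3,4-dihydro-2H-chromene F3 (the same compound as F2). Here the trans relationship rests on thermodynamic preference, not on retention, so the cis isomer would have to be separated. Bromine–lithium exchange (n-BuLi, THF, −78 °C) and addition to 8 returns to the route at 27.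

3. Step 7. The doubly ortho-substituted arylcopper may open the epoxide so slowly that addition to the ester carbonyl of 12, or decay of the Grignard reagent, takes over. Fallback, setting out from 11: the same bromine–magnesium exchange, then CuI (cat.) and (S)-glycidyl trityl ether, an epoxide without a carbonyl group, should give (2S)-1-[4,6-bis(benzyloxy)-3-bromo-2-{[tri(propan-2-yl)silyl]oxy}phenyl]-3-(trityloxy)propan-2-ol F4. Benzylation with BnBr and Ag2O gives the benzyl ether F5. TsOH in MeOH/CH2Cl2 removes the trityl group to give (2S)-2-(benzyloxy)-3-[4,6-bis(benzyloxy)-3-bromo-2-{[tri(propan-2-yl)silyl]oxy}phenyl]propan-1-ol F6. Oxidation with TEMPO (cat.) and PhI(OAc)2 in MeCN/H2O gives the corresponding (2S)-propanoic acid F7. Coupling with MeNH(OMe)·HCl (EDC·HCl, HOBt, iPr2NEt) returns to the route at 16.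

Further compounds
F1 | step 14 | (2R,3S)-3,5,7-tris(benzyloxy)-2-[3,4-bis(benzyloxy)phenyl]-3,4-dihydro-2H-chromene | c1c(OCc2ccccc2)cc(OCc2ccccc2)c2c1O[C@H](c1ccc(OCc3ccccc3)c(OCc3ccccc3)c1)[C@@H](OCc1ccccc1)C2
F2 | step 14 | (2R,3S)-8-bromo-3,5,7-tris(benzyloxy)-2-[3,4-bis(benzyloxy)phenyl]-3,4-dihydro-2H-chromene | Brc1c(OCc2ccccc2)cc(OCc2ccccc2)c2c1O[C@H](c1ccc(OCc3ccccc3)c(OCc3ccccc3)c1)[C@@H](OCc1ccccc1)C2
F3 | step 13 | (2R,3S)-8-bromo-3,5,7-tris(benzyloxy)-2-[3,4-bis(benzyloxy)phenyl]-3,4-dihydro-2H-chromene | Brc1c(OCc2ccccc2)cc(OCc2ccccc2)c2c1O[C@H](c1ccc(OCc3ccccc3)c(OCc3ccccc3)c1)[C@@H](OCc1ccccc1)C2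
F4 | step 7 | (2S)-1-[4,6-bis(benzyloxy)-3-bromo-2-{[tri(propan-2-yl)silyl]oxy}phenyl]-3-(trityloxy)propan-2-ol | C(c1ccccc1)(c1ccccc1)(c1ccccc1)OC[C@@H](O)Cc1c(O[Si](C(C)C)(C(C)C)C(C)C)c(Br)c(OCc2ccccc2)cc1OCc1ccccc1
F5 | step 7 | [2,4-bis(benzyloxy)-6-[(2S)-2-(benzyloxy)-3-(trityloxy)propyl]-3-bromophenoxy]tri(propan-2-yl)silane | C(c1ccccc1)(c1ccccc1)(c1ccccc1)OC[C@@H](OCc1ccccc1)Cc1c(O[Si](C(C)C)(C(C)C)C(C)C)c(Br)c(OCc2ccccc2)cc1OCc1ccccc1
F6 | step 7 | (2S)-2-(benzyloxy)-3-[4,6-bis(benzyloxy)-3-bromo-2-{[tri(propan-2-yl)silyl]oxy}phenyl]propan-1-ol | OC[C@@H](OCc1ccccc1)Cc1c(O[Si](C(C)C)(C(C)C)C(C)C)c(Br)c(OCc2ccccc2)cc1OCc1ccccc1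
F7 | step 7 | (2S)-2-(benzyloxy)-3-[4,6-bis(benzyloxy)-3-bromo-2-{[tri(propan-2-yl)silyl]oxy}phenyl]propanoic acid | OC(=O)[C@@H](OCc1ccccc1)Cc1c(O[Si](C(C)C)(C(C)C)C(C)C)c(Br)c(OCc2ccccc2)cc1OCc1ccccc1
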